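## Analysis of the target

Compound 20 is a (2S)-flavanone. Ring A is a phloroglucinol with hydroxyls at C5 and C7 and a prenyl group at C6. Ring C is the dihydropyranone (O1, C2, C3, C4=O). Ring B is attached at C2 and carries a prenyl group at C2', a hydroxyl at C3' and a methoxy group at C4'. The only stereocentre is C2. It is benzylic, bears the ring oxygen and lies β to the ketone, so it can be lost by retro-oxa-Michael ring opening under base, or by heterolysis of the C2–O1 bond under acid, which the para-methoxy group of ring B assists. Both prenyl groups sit ortho to phenols, and the C6 prenyl has a phenol on each side. Protic acid would therefore cyclise them to chromans or add across the double bonds, and hydrogenolysis is excluded. The difficulties are three: placing each prenyl group on the correct carbon (C6 and not C8; the crowded C2'), creating C2 late without scrambling it, and choosing phenol protection that comes off without acid or base. The plan rests on one structural fact. Ring A is the skeleton of 13, and C6, which carries the prenyl group, is para to C8a, which carries O1. Before the C4–C4a bond exists, C4a and C8 are therefore equivalent. Acylation at either carbon ortho to O1 gives the same 5,7-dioxygenated 6-prenyl chromanone.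

## Retrosynthetic reasoning

**20 to 19.** The three phenols are carried as tert-butyldimethylsilyl (TBS) ethers to the end. Only the three O–Si bonds are cut, with buffered fluoride, so neither the prenyl groups nor C2 meet acid or base.

**19 to 17 (through 18).** The C4–C4a bond is cut. It is the one bond of ring C whose formation leaves C2 untouched and for which ring A offers two equivalent nucleophilic carbons. This splits the molecule into two arenes joined by a three-carbon acid chain. The forward reaction is an intramolecular arene acylation of 17 via its acid chloride 18. It has to proceed without ionising the C2–O1 bond and without acid reaching the prenyl groups.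

**17 to 16 to 10 + 15.** The O1–C2 bond is cut next. Forming it by inversion of the (R)-carbinol 10 with the phenol 15 sets C2 under neutral conditions. The carboxyl group is carried as an allyl ester in 16 because it can be removed without hydroxide. Saponification would expel the β-aryloxy group and strip the aryl silyl ethers.

**15 to 14 to 13 to 11 + 12.** In ring A the C6–CH2 bond is cut back to phloroglucinol 11 and prenyl bromide 12. The triol 13 is fully silylated to 14. The one silyl ether with no ortho substituent, the one para to the prenyl group, is then removed to give the symmetric phenol 15.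

**10 to 9 to 8 to 6 + 7.** The stereocentre is traced to the ketone 9, reduced by asymmetric transfer hydrogenation. The C2–C3 bond is traced to an aldol addition of the enolate of allyl acetate 7 to aldehyde 6, followed by oxidation of the racemic aldol 8. Three reliable steps replace an acetate aldol of uncertain selectivity.

**6 to 5 to 4 to 3 to 1 + 2.** The C2'–CH2 bond is cut by an aromatic Claisen rearrangement of the 1,1-dimethylallyl ether 4. That ether comes from isovanillin 1 and the tertiary propargylic chloride 2 by etherification to 3 and semi-hydrogenation. The methoxy group blocks the other ortho position, so the allyl group can only move to C2' and arrives as a normal prenyl group in 5, which is silylated to 6.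

## Alternatives that were turned down

**Alternative 1:** Both C-prenyl bonds (C6–CH2 and C2'–CH2) are cut last and the flavanone core is taken intact.
- Forward route: the chiral-pool flavanone hesperetin A1 would be protected at O7 and etherified at O5 and O3' with 1,1-dimethylallyl groups to give A2. Heating A2 would move both groups to carbon in a double aromatic Claisen rearrangement and give A3.
- For: it is clearly the shortest plan. C2 comes from nature, and each migration has only one open ortho position (C4a and C4' are blocked).
- Against: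
  - The chelated peri 5-hydroxyl is the hardest position of a flavanone to alkylate with a tertiary electrophile. The base needed would open ring C by retro-oxa-Michael reaction and erase C2.
  - Heating a 2-(4-methoxyphenyl)chromanone to Claisen temperatures invites the same loss.
  - The methoxymethyl group of A3 must finally be removed with acid in the presence of three phenol/ortho-prenyl pairs.
- Comparison: Alternative 1 is stronger on step count. The chosen route places each prenyl group on a simple arene before assembly and creates C2 late, and the finished flavanone meets only buffered fluoride.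

**Alternative 2:** The C3–C4 bond is cut and C2 is created in the same step.
- Forward route: the salicylaldehyde 1-arylvinyl ether A4 would undergo intramolecular hydroacylation with a rhodium catalyst bearing a chiral bisphosphine. The aldehyde C–H adds across the enol ether to give A5.
- For: one catalytic step closes ring C and sets C2, with no leaving-group chemistry at the benzylic carbon. The free ortho-hydroxyl can chelate rhodium and restrain decarbonylation. On stereo-economy it is stronger than the chosen route, which needs a reduction, an inversion and an acylation for the same result.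
- Against:
  - Six-membered ketone formation by hydroacylation is much less developed than five-membered.
  - The alkene is 1,1-disubstituted, electron-rich and flanked by an ortho-prenyl arene, so both insertion and facial discrimination lack close precedent.
  - Two prenyl double bonds can engage the rhodium hydride.
  - A4 is a hindered enol ether next to an aldehyde and would itself take several uncertain steps.
  - Acidic removal of the methoxymethyl groups ends the route.
- Comparison: the chosen route instead uses only reactions with close precedent and confines its risk to one observable failure mode, heterolysis at C2.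

**Alternative 3:** Ring A is built de novo. C6–C7 and C4a–C5 are new bonds and C7–C8 is re-formed.
- Forward route: the chiral 3-alkoxycyclobutenone A6 would open thermally to a vinylketene and combine with the prenyl siloxyalkyne A7 in a benzannulation to give phenol A8.
- For: the oxygen of the (S)-carbinol is carried into A6 with its C–O bond intact, so no inversion at an ionisable benzylic carbon is needed. O5 and O7 emerge differentiated, so no selective desilylation is needed. On both points it is stronger than the chosen route.
- Against: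
  - A6 and A7 each need a multi-step preparation, and A7 is moisture-sensitive.
  - The benzylic oxygen of A6 is part of a vinylogous ester, a better leaving group than a phenoxide, and must survive prolonged heating.
  - A8 still has to be taken through ester cleavage and the same ring-closing acylation, so the plan adds steps without removing the central risk.
- Comparison: the chosen route reaches ring A in three steps from phloroglucinol 11 and uses its symmetry in place of differentiation.

Key step: step 13

Assumption: the (R,R)-configured transfer-hydrogenation catalyst is taken to reduce ketone 9 with the facial sense known for acetophenone-type ketones, giving the (R)-carbinol; if the assignment of 10 proved opposite, the enantiomeric catalyst would be used.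

Abbreviations: TBS = tert-butyldimethylsilyl; prenyl = 3-methylbut-2-en-1-yl.

## Route

Step 1
Reactants: 1 isovanillin (3-hydroxy-4-methoxybenzaldehyde); 2 3-chloro-3-methylbut-1-yne
Product: 3 4-methoxy-3-[(2-methylbut-3-yn-2-yl)oxy]benzaldehyde
Conditions: CuCl2·2H2O (cat.), DBU, MeCN, 0 °C
Reagents that add atoms: none
Why: Copper-catalysed O-alkylation of a phenol with a tertiary propargylic chloride; the acidic phenol of 1 reacts cleanly and the aldehyde is inert.

Step 2
Reactants: 3 4-methoxy-3-[(2-methylbut-3-yn-2-yl)oxy]benzaldehyde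
Product: 4 4-methoxy-3-[(2-methylbut-3-en-2-yl)oxy]benzaldehyde
Conditions: H2 (1 atm), Pd/CaCO3 poisoned with Pb(OAc)2 (Lindlar catalyst), quinoline, EtOAc, rt
Reagents that add atoms: none
Why: Lindlar semi-hydrogenation of a terminal alkyne stops at the alkene; the aldehyde and aryl ether are not reduced under these conditions.

Step 3
Reactants: 4 4-methoxy-3-[(2-methylbut-3-en-2-yl)oxy]benzaldehyde
Product: 5 3-hydroxy-4-methoxy-2-prenylbenzaldehyde
Conditions: xylenes, 130 °C
Reagents that add atoms: none
Why: Aromatic Claisen rearrangement; the [3,3] shift delivers the unsubstituted allyl terminus to the only free ortho carbon (the other bears the methoxy group), so the tertiary ether becomes a normal prenyl group, and tautomerisation restores the phenol.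

Step 4
Reactants: 5 3-hydroxy-4-methoxy-2-prenylbenzaldehyde
Product: 6 3-(TBS-oxy)-4-methoxy-2-prenylbenzaldehyde
Conditions: TBSCl, imidazole, DMF, rt
Reagents that add atoms: tert-butyldimethylsilyl chloride, CC(C)(C)[Si](C)(C)Cl
Why: Standard silylation of a phenol; the flanked aryl silyl ether is robust toward all later steps up to the final fluoride treatment.

Step 5
Reactants: 6 3-(TBS-oxy)-4-methoxy-2-prenylbenzaldehyde; 7 allyl acetate
Product: 8 allyl 3-hydroxy-3-[3-(TBS-oxy)-4-methoxy-2-prenylphenyl]propanoate (racemic)
Conditions: LDA, THF, −78 °C; then AcOH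
Reagents that add atoms: none
Why: Aldol addition of the lithium enolate of an acetate ester to a non-enolisable aromatic aldehyde; at −78 °C the aryl silyl ether and the allyl ester are untouched.

Step 6
Reactants: 8 allyl 3-hydroxy-3-[3-(TBS-oxy)-4-methoxy-2-prenylphenyl]propanoate (racemic)
Product: 9 allyl 3-oxo-3-[3-(TBS-oxy)-4-methoxy-2-prenylphenyl]propanoate
Conditions: Dess–Martin periodinane, NaHCO3, CH2Cl2, 0 °C to rt
Reagents that add atoms: none
Why: Dess–Martin oxidation of a benzylic secondary alcohol to the β-keto ester under buffered, non-acidic conditions that spare the prenyl and allyl double bonds.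

Step 7
Reactants: 9 allyl 3-oxo-3-[3-(TBS-oxy)-4-methoxy-2-prenylphenyl]propanoate
Product: 10 allyl (3R)-3-hydroxy-3-[3-(TBS-oxy)-4-methoxy-2-prenylphenyl]propanoate
Conditions: RuCl[(R,R)-TsDPEN](p-cymene) (cat.), HCO2H/Et3N azeotrope, DMF, rt
Reagents that add atoms: none
Why: Noyori–Ikariya asymmetric transfer hydrogenation of an aryl β-keto ester; the catalyst places the aryl group under its arene ligand and delivers hydride to the Si face of the ketone, setting the (R)-carbinol, and the outer-sphere hydride transfer does not touch isolated alkenes.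

Step 8
Reactants: 11 phloroglucinol (benzene-1,3,5-triol); 12 prenyl bromide (1-bromo-3-methylbut-2-ene)
Product: 13 2-prenylbenzene-1,3,5-triol
Conditions: DBU, THF, 0 °C to rt (11 in excess)
Reagents that add atoms: none
Why: C-alkylation of the ambident phloroglucinol anion with an allylic bromide; excess 11 holds back dialkylation, and all three ring carbons are equivalent, so only one mono-C-prenyl product is possible.

Step 9
Reactants: 13 2-prenylbenzene-1,3,5-triol
Product: 14 1,3,5-tris(TBS-oxy)-2-prenylbenzene
Conditions: TBSCl (excess), imidazole, DMF, rt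
Reagents that add atoms: tert-butyldimethylsilyl chloride, CC(C)(C)[Si](C)(C)Cl
Why: Exhaustive silylation of the three phenols; it removes the acidity that would otherwise let the ortho-prenyl phenols cyclise.

Step 10
Reactants: 14 1,3,5-tris(TBS-oxy)-2-prenylbenzene
Product: 15 3,5-bis(TBS-oxy)-4-prenylphenol
Conditions: K2CO3 (cat.), MeOH/THF, −20 to 0 °C
Reagents that add atoms: none
Why: Base-mediated methanolysis of an aryl silyl ether; methoxide attacks the silicon of the ether para to the prenyl group, the only one without an ortho substituent, and the phenoxide formed makes the remaining two aryloxy groups poorer leaving groups, which favours stopping after one cleavage.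

Step 11
Reactants: 10 allyl (3R)-3-hydroxy-3-[3-(TBS-oxy)-4-methoxy-2-prenylphenyl]propanoate; 15 3,5-bis(TBS-oxy)-4-prenylphenol
Product: 16 allyl (3S)-3-[3,5-bis(TBS-oxy)-4-prenylphenoxy]-3-[3-(TBS-oxy)-4-methoxy-2-prenylphenyl]propanoate
Conditions: PPh3, DIAD, toluene, 0 °C to rt
Reagents that add atoms: none
Why: Mitsunobu etherification; the unhindered phenoxide of 15 displaces the alkoxyphosphonium of 10 in an SN2 step with inversion, turning the (R)-carbinol into the (S)-aryl ether, and the non-polar solvent and low temperature are chosen to disfavour ion-pair formation at the benzylic carbon.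

Step 12
Reactants: 16 allyl (3S)-3-[3,5-bis(TBS-oxy)-4-prenylphenoxy]-3-[3-(TBS-oxy)-4-methoxy-2-prenylphenyl]propanoate
Product: 17 (3S)-3-[3,5-bis(TBS-oxy)-4-prenylphenoxy]-3-[3-(TBS-oxy)-4-methoxy-2-prenylphenyl]propanoic acid
Conditions: Pd(PPh3)4 (cat.), morpholine, THF, rt; pH 5 buffer work-up
Reagents that add atoms: none
Why: Tsuji–Trost deallylation; Pd(PPh3)4 ionises only the allyl ester and morpholine captures the allyl group, so the acid is freed without hydroxide, which would eliminate the β-aryloxy group and cleave the aryl silyl ethers.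

Step 13
Reactants: 17 (3S)-3-[3,5-bis(TBS-oxy)-4-prenylphenoxy]-3-[3-(TBS-oxy)-4-methoxy-2-prenylphenyl]propanoic acid
Product: 19 (2S)-5,7-bis(TBS-oxy)-2-[3-(TBS-oxy)-4-methoxy-2-prenylphenyl]-6-prenyl-2,3-dihydro-4H-chromen-4-one, via acid chloride 18 (not isolated)
Conditions: 1-chloro-N,N,2-trimethylprop-1-en-1-amine, CH2Cl2, 0 °C; then ZnCl2 (Et2O solution), 2,6-di-tert-butyl-4-methylpyridine, CH2Cl2, −40 to 0 °C
Reagents that add atoms: 1-chloro-N,N,2-trimethylprop-1-en-1-amine, CC(C)=C(Cl)N(C)C (supplies the chlorine of 18; none of its atoms remain in 19)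
Why: Intramolecular Friedel–Crafts acylation, the established closure of 3-aryl-3-aryloxypropanoic acids to flavanones: the chloroenamine turns 17 into acid chloride 18 without releasing acid, ZnCl2 polarises the C–Cl bond, C4a of ring A attacks the acyl carbon, and loss of the proton from the Wheland intermediate to the hindered pyridine restores the arene and forms C4–C4a. Ring C closes as a six-membered ring, 6-exo-trig on the activated acyl chloride (6-exo-dig if a free acylium ion is involved). No stereocentre is formed; C2 keeps the S configuration from step 11 provided the C2–O1 bond does not ionise, which the weak Lewis acid, the low temperature and the absence of free acid are chosen to secure. No regiochemical choice arises, because the two carbons ortho to O1 are equivalent before the bond forms and either gives the 5,7-dioxygenated 6-prenyl pattern. Chemoselectivity is needed against acylation of ring B at C6' (a five-membered indanone closure at a carbon activated by a single, twisted silyloxy group) and against attack by the prenyl double bond of ring B (a seven-membered closure); the triply oxygen-activated ring A and the six-membered transition state should outrun both. The pyridine base, too hindered to bind zinc, takes up the HCl and so protects the prenyl double bonds from hydrochlorination.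

Step 14
Reactants: 19 (2S)-5,7-bis(TBS-oxy)-2-[3-(TBS-oxy)-4-methoxy-2-prenylphenyl]-6-prenyl-2,3-dihydro-4H-chromen-4-one
Product: 20 (2S)-5,7-dihydroxy-2-[3-hydroxy-4-methoxy-2-prenylphenyl]-6-prenyl-2,3-dihydro-4H-chromen-4-one
Conditions: HF·pyridine, pyridine, THF, 0 °C to rt
Reagents that add atoms: none
Why: Fluoride cleavage of aryl silyl ethers; the pyridine buffer keeps the medium too weakly acidic to cyclise the ortho-prenyl phenols and too weakly basic to open ring C, so C2 is not disturbed.

## Compound list

1 | isovanillin (3-hydroxy-4-methoxybenzaldehyde) | COc1ccc(C=O)cc1O | starting material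
2 | 3-chloro-3-methylbut-1-yne | CC(C)(Cl)C#C | starting material
3 | 4-methoxy-3-[(2-methylbut-3-yn-2-yl)oxy]benzaldehyde | COc1ccc(C=O)cc1OC(C)(C)C#C | intermediate
4 | 4-methoxy-3-[(2-methylbut-3-en-2-yl)oxy]benzaldehyde | COc1ccc(C=O)cc1OC(C)(C)C=C | intermediate
5 | 3-hydroxy-4-methoxy-2-(3-methylbut-2-en-1-yl)benzaldehyde | COc1ccc(C=O)c(CC=C(C)C)c1O | intermediate
6 | 3-[(tert-butyldimethylsilyl)oxy]-4-methoxy-2-(3-methylbut-2-en-1-yl)benzaldehyde | COc1ccc(C=O)c(CC=C(C)C)c1O[Si](C)(C)C(C)(C)C | intermediate
7 | allyl acetate (prop-2-en-1-yl acetate) | CC(=O)OCC=C | starting material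
8 | allyl 3-hydroxy-3-{3-[(tert-butyldimethylsilyl)oxy]-4-methoxy-2-(3-methylbut-2-en-1-yl)phenyl}propanoate (racemic) | COc1ccc(C(O)CC(=O)OCC=C)c(CC=C(C)C)c1O[Si](C)(C)C(C)(C)C | intermediate
9 | allyl 3-oxo-3-{3-[(tert-butyldimethylsilyl)oxy]-4-methoxy-2-(3-methylbut-2-en-1-yl)phenyl}propanoate | COc1ccc(C(=O)CC(=O)OCC=C)c(CC=C(C)C)c1O[Si](C)(C)C(C)(C)C | intermediate
10 | allyl (3R)-3-hydroxy-3-{3-[(tert-butyldimethylsilyl)oxy]-4-methoxy-2-(3-methylbut-2-en-1-yl)phenyl}propanoate | C=CCOC(=O)C[C@@H](O)c1ccc(OC)c(O[Si](C)(C)C(C)(C)C)c1CC=C(C)C | intermediate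
11 | phloroglucinol (benzene-1,3,5-triol) | Oc1cc(O)cc(O)c1 | starting material
12 | prenyl bromide (1-bromo-3-methylbut-2-ene) | CC(C)=CCBr | starting material
13 | 2-(3-methylbut-2-en-1-yl)benzene-1,3,5-triol | CC(C)=CCc1c(O)cc(O)cc1O | intermediate
14 | 1,3,5-tris[(tert-butyldimethylsilyl)oxy]-2-(3-methylbut-2-en-1-yl)benzene | CC(C)=CCc1c(O[Si](C)(C)C(C)(C)C)cc(O[Si](C)(C)C(C)(C)C)cc1O[Si](C)(C)C(C)(C)C | intermediate
15 | 3,5-bis[(tert-butyldimethylsilyl)oxy]-4-(3-methylbut-2-en-1-yl)phenol | CC(C)=CCc1c(O[Si](C)(C)C(C)(C)C)cc(O)cc1O[Si](C)(C)C(C)(C)C | intermediate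
16 | allyl (3S)-3-{3,5-bis[(tert-butyldimethylsilyl)oxy]-4-(3-methylbut-2-en-1-yl)phenoxy}-3-{3-[(tert-butyldimethylsilyl)oxy]-4-methoxy-2-(3-methylbut-2-en-1-yl)phenyl}propanoate | C=CCOC(=O)C[C@H](Oc1cc(O[Si](C)(C)C(C)(C)C)c(CC=C(C)C)c(O[Si](C)(C)C(C)(C)C)c1)c1ccc(OC)c(O[Si](C)(C)C(C)(C)C)c1CC=C(C)C | intermediate
17 | (3S)-3-{3,5-bis[(tert-butyldimethylsilyl)oxy]-4-(3-methylbut-2-en-1-yl)phenoxy}-3-{3-[(tert-butyldimethylsilyl)oxy]-4-methoxy-2-(3-methylbut-2-en-1-yl)phenyl}propanoic acid | OC(=O)C[C@H](Oc1cc(O[Si](C)(C)C(C)(C)C)c(CC=C(C)C)c(O[Si](C)(C)C(C)(C)C)c1)c1ccc(OC)c(O[Si](C)(C)C(C)(C)C)c1CC=C(C)C | intermediate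
18 | (3S)-3-{3,5-bis[(tert-butyldimethylsilyl)oxy]-4-(3-methylbut-2-en-1-yl)phenoxy}-3-{3-[(tert-butyldimethylsilyl)oxy]-4-methoxy-2-(3-methylbut-2-en-1-yl)phenyl}propanoyl chloride | ClC(=O)C[C@H](Oc1cc(O[Si](C)(C)C(C)(C)C)c(CC=C(C)C)c(O[Si](C)(C)C(C)(C)C)c1)c1ccc(OC)c(O[Si](C)(C)C(C)(C)C)c1CC=C(C)C | intermediate
19 | (2S)-5,7-bis[(tert-butyldimethylsilyl)oxy]-2-{3-[(tert-butyldimethylsilyl)oxy]-4-methoxy-2-(3-methylbut-2-en-1-yl)phenyl}-6-(3-methylbut-2-en-1-yl)-2,3-dihydro-4H-chromen-4-one | COc1ccc([C@@H]2CC(=O)c3c(cc(O[Si](C)(C)C(C)(C)C)c(CC=C(C)C)c3O[Si](C)(C)C(C)(C)C)O2)c(CC=C(C)C)c1O[Si](C)(C)C(C)(C)C | intermediate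
20 | (2S)-5,7-dihydroxy-2-[3-hydroxy-4-methoxy-2-(3-methylbut-2-en-1-yl)phenyl]-6-(3-methylbut-2-en-1-yl)-2,3-dihydro-4H-chromen-4-one | COc1ccc([C@@H]2CC(=O)c3c(cc(O)c(CC=C(C)C)c3O)O2)c(CC=C(C)C)c1O | target

## Step count and least certain steps

Total: 14 steps. Longest linear sequence: 11 steps (steps 1–7 and 11–14 from isovanillin). The ring A branch (steps 8–10) joins at step 11.

**Step 13 (key step).**
- Risk: heterolysis of the C2–O1 bond is the most likely failure. The carbon is a para-methoxybenzylic centre and the Lewis acid can activate the aryloxy group. The result would be loss of configuration at C2 or β-elimination, before or after ring closure. Lesser risks are HCl addition to the prenyl groups if the base is overwhelmed, and acylation of ring B. Partial loss of the C5 silyl group next to the new ketone would be harmless, since step 14 removes it.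
- Fallback: a polarity-reversed closure that forms the same C4–C4a bond with no Lewis acid. It sets out from 15 and 10 and returns at 19.
  - Phenol 15 would be iodinated ortho to the hydroxyl with N-iodosuccinimide at low temperature to give 2-iodo-3,5-bis(TBS-oxy)-4-prenylphenol F1.
  - Ester 10 would be converted with N,O-dimethylhydroxylamine hydrochloride and i-PrMgCl into the Weinreb amide (3R)-3-hydroxy-N-methoxy-N-methyl-3-[3-(TBS-oxy)-4-methoxy-2-prenylphenyl]propanamide F2.
  - Mitsunobu coupling of F1 and F2 would give (3S)-3-[2-iodo-3,5-bis(TBS-oxy)-4-prenylphenoxy]-N-methoxy-N-methyl-3-[3-(TBS-oxy)-4-methoxy-2-prenylphenyl]propanamide F3.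
  - Iodine–magnesium exchange on F3 with i-PrMgCl·LiCl in THF at −40 to 0 °C would generate the arylmagnesium at C4a. It adds to the Weinreb amide in a Parham-type cyclisation and gives 19 on work-up. The Grignard reagent is weakly basic and is not prone to silyl migration from the neighbouring oxygen.

**Step 11.**
- Risk: dehydration of the β-hydroxy ester to the cinnamate, because the Mitsunobu betaine can remove an acidic α-proton from the activated alcohol. Partial erosion of enantiomeric purity through an ion pair at the para-methoxybenzylic carbon is the second risk.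
- Fallback: the chain is carried at the alcohol oxidation level, where no acidic α-protons exist. It sets out from 10 and returns at 17.
  - Reduction of 10 with LiBH4 would give (1R)-1-[3-(TBS-oxy)-4-methoxy-2-prenylphenyl]propane-1,3-diol F4.
  - Selective acylation of the primary hydroxyl with pivaloyl chloride and pyridine would give (3R)-3-hydroxy-3-[3-(TBS-oxy)-4-methoxy-2-prenylphenyl]propyl pivalate F5.
  - Mitsunobu coupling with 15 would give (3S)-3-[3,5-bis(TBS-oxy)-4-prenylphenoxy]-3-[3-(TBS-oxy)-4-methoxy-2-prenylphenyl]propyl pivalate F6.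
  - Reductive removal of the pivalate with DIBAL-H at −78 °C would give (3S)-3-[3,5-bis(TBS-oxy)-4-prenylphenoxy]-3-[3-(TBS-oxy)-4-methoxy-2-prenylphenyl]propan-1-ol F7.
  - Oxidation of F7 with catalytic TEMPO and PhI(OAc)2 in aqueous MeCN would give acid 17.

**Step 10.**
- Risk: poor discrimination between the unflanked silyl ether and the two that have the prenyl group as ortho neighbour, and cleavage beyond the mono-phenol stage. Wrongly cleaved material could be re-silylated to 14 and recycled.
- Fallback: the unhindered oxygen is marked first with an orthogonal acyl group. It sets out from 13 and returns at 15.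
  - Pivaloyl chloride and pyridine at low temperature would acylate the least hindered hydroxyl of 13 to give 3,5-dihydroxy-4-prenylphenyl pivalate F8.
  - Silylation of the two remaining phenols would give 3,5-bis(TBS-oxy)-4-prenylphenyl pivalate F9.
  - DIBAL-H at −78 °C would remove the pivalate without touching the silyl ethers and give 15.

**Step 3.**
- Risk: thermal loss of the tertiary allyl group by elimination, which regenerates the phenol, and cyclisation of the product phenol onto its new prenyl group on prolonged heating.
- Fallback: the C2'–CH2 bond is made by cross-coupling. It sets out from 1 and returns at 5.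
  - Bromination of 1 with Br2 and NaOAc in AcOH would occur between the hydroxyl and the formyl-bearing carbon and give 2-bromo-3-hydroxy-4-methoxybenzaldehyde F10.
  - Suzuki–Miyaura coupling of F10 with prenylboronic acid pinacol ester would give 5. It would use Pd(OAc)2, a bulky biaryl dialkylphosphine and K3PO4 in aqueous THF, with the ligand chosen to favour coupling at the unsubstituted allyl terminus.

## Further compounds

F1 | step 13 | 2-iodo-3,5-bis[(tert-butyldimethylsilyl)oxy]-4-(3-methylbut-2-en-1-yl)phenol | CC(C)=CCc1c(O[Si](C)(C)C(C)(C)C)cc(O)c(I)c1O[Si](C)(C)C(C)(C)C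
F2 | step 13 | (3R)-3-hydroxy-N-methoxy-N-methyl-3-{3-[(tert-butyldimethylsilyl)oxy]-4-methoxy-2-(3-methylbut-2-en-1-yl)phenyl}propanamide | CON(C)C(=O)C[C@@H](O)c1ccc(OC)c(O[Si](C)(C)C(C)(C)C)c1CC=C(C)C
F3 | step 13 | (3S)-3-{2-iodo-3,5-bis[(tert-butyldimethylsilyl)oxy]-4-(3-methylbut-2-en-1-yl)phenoxy}-N-methoxy-N-methyl-3-{3-[(tert-butyldimethylsilyl)oxy]-4-methoxy-2-(3-methylbut-2-en-1-yl)phenyl}propanamide | CON(C)C(=O)C[C@H](Oc1cc(O[Si](C)(C)C(C)(C)C)c(CC=C(C)C)c(O[Si](C)(C)C(C)(C)C)c1I)c1ccc(OC)c(O[Si](C)(C)C(C)(C)C)c1CC=C(C)C
F4 | step 11 | (1R)-1-{3-[(tert-butyldimethylsilyl)oxy]-4-methoxy-2-(3-methylbut-2-en-1-yl)phenyl}propane-1,3-diol | OCC[C@@H](O)c1ccc(OC)c(O[Si](C)(C)C(C)(C)C)c1CC=C(C)C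
F5 | step 11 | (3R)-3-hydroxy-3-{3-[(tert-butyldimethylsilyl)oxy]-4-methoxy-2-(3-methylbut-2-en-1-yl)phenyl}propyl pivalate | CC(C)(C)C(=O)OCC[C@@H](O)c1ccc(OC)c(O[Si](C)(C)C(C)(C)C)c1CC=C(C)C
F6 | step 11 | (3S)-3-{3,5-bis[(tert-butyldimethylsilyl)oxy]-4-(3-methylbut-2-en-1-yl)phenoxy}-3-{3-[(tert-butyldimethylsilyl)oxy]-4-methoxy-2-(3-methylbut-2-en-1-yl)phenyl}propyl pivalate | CC(C)(C)C(=O)OCC[C@H](Oc1cc(O[Si](C)(C)C(C)(C)C)c(CC=C(C)C)c(O[Si](C)(C)C(C)(C)C)c1)c1ccc(OC)c(O[Si](C)(C)C(C)(C)C)c1CC=C(C)C
F7 | step 11 | (3S)-3-{3,5-bis[(tert-butyldimethylsilyl)oxy]-4-(3-methylbut-2-en-1-yl)phenoxy}-3-{3-[(tert-butyldimethylsilyl)oxy]-4-methoxy-2-(3-methylbut-2-en-1-yl)phenyl}propan-1-ol | OCC[C@H](Oc1cc(O[Si](C)(C)C(C)(C)C)c(CC=C(C)C)c(O[Si](C)(C)C(C)(C)C)c1)c1ccc(OC)c(O[Si](C)(C)C(C)(C)C)c1CC=C(C)C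
F8 | step 10 | 3,5-dihydroxy-4-(3-methylbut-2-en-1-yl)phenyl pivalate | CC(C)=CCc1c(O)cc(OC(=O)C(C)(C)C)cc1O
F9 | step 10 | 3,5-bis[(tert-butyldimethylsilyl)oxy]-4-(3-methylbut-2-en-1-yl)phenyl pivalate | CC(C)=CCc1c(O[Si](C)(C)C(C)(C)C)cc(OC(=O)C(C)(C)C)cc1O[Si](C)(C)C(C)(C)C
F10 | step 3 | 2-bromo-3-hydroxy-4-methoxybenzaldehyde | COc1ccc(C=O)c(Br)c1O
A1 | alternative 1 | (2S)-hesperetin, (2S)-5,7-dihydroxy-2-(3-hydroxy-4-methoxyphenyl)chroman-4-one | COc1ccc([C@@H]2CC(=O)c3c(O)cc(O)cc3O2)cc1O
A2 | alternative 1 | (2S)-7-(methoxymethoxy)-5-[(2-methylbut-3-en-2-yl)oxy]-2-{4-methoxy-3-[(2-methylbut-3-en-2-yl)oxy]phenyl}chroman-4-one | COc1ccc([C@@H]2CC(=O)c3c(OC(C)(C)C=C)cc(OCOC)cc3O2)cc1OC(C)(C)C=C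
A3 | alternative 1 | (2S)-5-hydroxy-2-[3-hydroxy-4-methoxy-2-(3-methylbut-2-en-1-yl)phenyl]-7-(methoxymethoxy)-6-(3-methylbut-2-en-1-yl)chroman-4-one | COc1ccc([C@@H]2CC(=O)c3c(cc(OCOC)c(CC=C(C)C)c3O)O2)c(CC=C(C)C)c1O
A4 | alternative 2 | 2-hydroxy-4-(methoxymethoxy)-3-(3-methylbut-2-en-1-yl)-6-({1-[4-methoxy-3-(methoxymethoxy)-2-(3-methylbut-2-en-1-yl)phenyl]ethenyl}oxy)benzaldehyde | O=Cc1c(O)c(CC=C(C)C)c(OCOC)cc1OC(=C)c1ccc(OC)c(OCOC)c1CC=C(C)C
A5 | alternative 2 | (2S)-5-hydroxy-7-(methoxymethoxy)-2-[4-methoxy-3-(methoxymethoxy)-2-(3-methylbut-2-en-1-yl)phenyl]-6-(3-methylbut-2-en-1-yl)chroman-4-one | COCOc1c(OC)ccc([C@@H]2CC(=O)c3c(cc(OCOC)c(CC=C(C)C)c3O)O2)c1CC=C(C)C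
A6 | alternative 3 | methyl (3S)-3-{3-[(tert-butyldimethylsilyl)oxy]-4-methoxy-2-(3-methylbut-2-en-1-yl)phenyl}-3-[(3-oxocyclobut-1-en-1-yl)oxy]propanoate | COC(=O)C[C@H](OC1=CC(=O)C1)c1ccc(OC)c(O[Si](C)(C)C(C)(C)C)c1CC=C(C)C
A7 | alternative 3 | triisopropyl[(5-methylhex-4-en-1-yn-1-yl)oxy]silane | CC(C)=CCC#CO[Si](C(C)C)(C(C)C)C(C)C
A8 | alternative 3 | methyl (3S)-3-[3-hydroxy-4-(3-methylbut-2-en-1-yl)-5-(triisopropylsilyloxy)phenoxy]-3-{3-[(tert-butyldimethylsilyl)oxy]-4-methoxy-2-(3-methylbut-2-en-1-yl)phenyl}propanoate | COC(=O)C[C@H](Oc1cc(O)c(CC=C(C)C)c(O[Si](C(C)C)(C(C)C)C(C)C)c1)c1ccc(OC)c(O[Si](C)(C)C(C)(C)C)c1CC=C(C)C
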